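## Retrosynthetic overview

1. The route rests on the O1–C8a aryl ether bond of ring C (the dihydropyran ring). It is closed last, between the C2 benzylic hydroxyl and a C8a bromide on ring A, in an open-chain anti-1,2-diol monoether that already carries C2 (R) and C3 (S). Ring C is the only ring formed; rings A and B and the 3-hydroxyphenyl ring are bought.
2. The anti alcohol comes from chelation-controlled Zn(BH4)2 reduction of an α-benzyloxy aryl ketone (sets C2). The ketone is made from a Weinreb amide and the ring B aryl Grignard (C2–C1' bond).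
3. The amide comes from an (S)-aryl lactate, formed by CuI-catalysed opening of methyl (S)-glycidate (source of C3) with the ring A aryl Grignard (C4–C4a bond).
4. That Grignard comes from a 1-bromo-2-iodo bibenzyl. Iodine is placed para to OMe on 3-bromo-5-methoxybenzaldehyde, where it marks C4a and the bromine becomes C8a. Wittig olefination and diimide reduction then add the arylethyl chain at C5.
5. All three hydroxyls travel as benzyl ethers and are freed in one final hydrogenolysis.

Key step: step 10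

Assumption: the SMILES is read as the (2R,3S), 2,3-trans flavan-3-ol, and the benzyl-protected building blocks 3 and 13 and the glycidate 8 are taken as catalogue compounds.

## Route

Step 1
Reactants: 1 3-bromo-5-methoxybenzaldehyde
Product: 2 3-bromo-2-iodo-5-methoxybenzaldehyde
Conditions: NIS, TFA, rt, dark
Reagents that add atoms: N-iodosuccinimide, O=C1CCC(=O)N1I
Why: Electrophilic aromatic iodination: every free position of 1 lies between two substituents, so sterics do not discriminate and the para-directing methoxy group should place iodine at C2 (between CHO and Br), as in the halogenation of 3-methoxybenzaldehyde.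

Step 2
Reactants: 3 1-(benzyloxy)-3-(bromomethyl)benzene
Product: 4 [3-(benzyloxy)benzyl]triphenylphosphonium bromide
Conditions: PPh3, toluene, reflux
Reagents that add atoms: triphenylphosphine, c1ccc(cc1)P(c1ccccc1)c1ccccc1
Why: SN2 quaternisation of triphenylphosphine by the benzylic bromide, with the salt expected to crystallise from toluene.

Step 3
Reactants: 2 3-bromo-2-iodo-5-methoxybenzaldehyde; 4 [3-(benzyloxy)benzyl]triphenylphosphonium bromide
Product: 6 3-{2-[3-(benzyloxy)phenyl]ethenyl}-1-bromo-2-iodo-5-methoxybenzene (E/Z mixture), via benzylidene ylide 5 (not isolated)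
Conditions: KOtBu, THF, 0 °C; then 2, 0 °C to rt
Reagents that add atoms: none
Why: Wittig olefination of the semi-stabilised benzylic ylide with the aldehyde; the E/Z mixture is of no consequence because the alkene is reduced next, and the ylide does not touch C–I or C–Br.

Step 4
Reactants: 6 3-{2-[3-(benzyloxy)phenyl]ethenyl}-1-bromo-2-iodo-5-methoxybenzene
Product: 7 3-{2-[3-(benzyloxy)phenyl]ethyl}-1-bromo-2-iodo-5-methoxybenzene
Conditions: TsNHNH2, NaOAc, DME/H2O, reflux
Reagents that add atoms: none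
Why: Diimide reduction: diimide released from the sulfonylhydrazide transfers two hydrogens to the stilbene C=C in a concerted syn addition and, being metal-free, should leave C–I, C–Br and the benzyl ether intact.

Step 5
Reactants: 7 3-{2-[3-(benzyloxy)phenyl]ethyl}-1-bromo-2-iodo-5-methoxybenzene; 8 methyl (2S)-oxirane-2-carboxylate
Product: 10 methyl (2S)-3-(2-{2-[3-(benzyloxy)phenyl]ethyl}-6-bromo-4-methoxyphenyl)-2-hydroxypropanoate, via arylmagnesium chloride 9 (not isolated)
Conditions: iPrMgCl·LiCl, THF, −40 °C; then CuI (10 mol%), 8, −40 to −20 °C; aq NH4Cl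
Reagents that add atoms: none
Why: Iodine–magnesium exchange is much faster at C–I than at C–Br and the ortho-bromo arylmagnesium is stable at these temperatures; copper-catalysed SN2 opening of the glycidate at its unsubstituted carbon (aryl lactate synthesis) forms C4–C4a without touching the stereocentre, so C3 is (S) as delivered by 8.

Step 6
Reactants: 10 methyl (2S)-3-(2-{2-[3-(benzyloxy)phenyl]ethyl}-6-bromo-4-methoxyphenyl)-2-hydroxypropanoate
Product: 11 methyl (2S)-2-(benzyloxy)-3-(2-{2-[3-(benzyloxy)phenyl]ethyl}-6-bromo-4-methoxyphenyl)propanoate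
Conditions: BnBr, Ag2O, CH2Cl2, 4 Å MS, rt, dark
Reagents that add atoms: benzyl bromide, BrCc1ccccc1
Why: Silver-oxide-mediated Williamson (Purdie) benzylation works without a strong base, so the α-hydroxy ester is etherified without enolisation and the C3 configuration is kept.

Step 7
Reactants: 11 methyl (2S)-2-(benzyloxy)-3-(2-{2-[3-(benzyloxy)phenyl]ethyl}-6-bromo-4-methoxyphenyl)propanoate
Product: 12 (2S)-2-(benzyloxy)-3-(2-{2-[3-(benzyloxy)phenyl]ethyl}-6-bromo-4-methoxyphenyl)-N-methoxy-N-methylpropanamide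
Conditions: MeNHOMe·HCl, iPrMgCl, THF, −20 °C; then 11, −20 to 0 °C
Reagents that add atoms: N,O-dimethylhydroxylamine hydrochloride, CNOC.Cl
Why: Weinreb amide formation by aminolysis of the methyl ester with the chloromagnesium amide; premixing consumes the Grignard base, so neither the aryl bromide nor the α-stereocentre should be attacked.

Step 8
Reactants: 12 (2S)-2-(benzyloxy)-3-(2-{2-[3-(benzyloxy)phenyl]ethyl}-6-bromo-4-methoxyphenyl)-N-methoxy-N-methylpropanamide; 13 1-(benzyloxy)-4-bromo-2-methoxybenzene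
Product: 15 (2S)-2-(benzyloxy)-1-[4-(benzyloxy)-3-methoxyphenyl]-3-(2-{2-[3-(benzyloxy)phenyl]ethyl}-6-bromo-4-methoxyphenyl)propan-1-one, via arylmagnesium bromide 14 (not isolated)
Conditions: 13, Mg, THF, 40 °C; then 12, THF, 0 °C; aq NH4Cl
Reagents that add atoms: none
Why: Weinreb ketone synthesis: the aryl Grignard adds once to give a stable magnesium chelate that collapses to the ketone only on quench, which prevents over-addition and keeps the α-benzyloxy centre from enolising.

Step 9
Reactants: 15 (2S)-2-(benzyloxy)-1-[4-(benzyloxy)-3-methoxyphenyl]-3-(2-{2-[3-(benzyloxy)phenyl]ethyl}-6-bromo-4-methoxyphenyl)propan-1-one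
Product: 16 (1R,2S)-2-(benzyloxy)-1-[4-(benzyloxy)-3-methoxyphenyl]-3-(2-{2-[3-(benzyloxy)phenyl]ethyl}-6-bromo-4-methoxyphenyl)propan-1-ol
Conditions: Zn(BH4)2, Et2O, −30 to 0 °C; aq NH4Cl
Reagents that add atoms: none
Why: Chelation-controlled (Cram-chelate) reduction: zinc bridges the carbonyl and the α-benzyloxy oxygen and hydride is delivered to the face of the five-membered chelate opposite the C4 methylene substituent, which should give the anti (1R,2S) alcohol and so sets C2.

Step 10
Reactants: 16 (1R,2S)-2-(benzyloxy)-1-[4-(benzyloxy)-3-methoxyphenyl]-3-(2-{2-[3-(benzyloxy)phenyl]ethyl}-6-bromo-4-methoxyphenyl)propan-1-ol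
Product: 17 (2R,3S)-3-(benzyloxy)-2-[4-(benzyloxy)-3-methoxyphenyl]-5-{2-[3-(benzyloxy)phenyl]ethyl}-7-methoxy-3,4-dihydro-2H-chromene
Conditions: Pd2(dba)3 (2.5 mol%), 2-(di-tert-butylphosphino)-1,1'-binaphthyl (6 mol%), Cs2CO3, toluene, 80 °C
Reagents that add atoms: none
Why: Zerovalent palladium inserts into the C8a–Br bond, Cs2CO3 deprotonates the C2 hydroxyl and exchanges bromide for the alkoxide on the divalent arylpalladium centre, and C–O reductive elimination from the resulting seven-membered aryl(alkoxo)palladium chelate forms O1–C8a. The closest known reaction type is the palladium-catalysed intramolecular etherification of aryl bromides with secondary alcohols under bulky di-tert-butyl biaryl phosphines, which gives chromans with retention at the carbinol carbon. Ring C closes in a 6-exo sense onto the arene carbon and is the only ring formed. No stereocentre is created and neither the C2–O nor the C3–O bond is broken, so the anti relationship of 16 maps onto the 2,3-trans relationship of 17. The step needs the benzylic oxygen alone to reach the metal and C–O reductive elimination to outrun β-hydride elimination of the alkoxide: the benzyl ether on the C3 oxygen removes the competing five-membered closure, and the bulky electron-rich ligand together with the favourable six-membered closure should favour reductive elimination.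

Step 11
Reactants: 17 (2R,3S)-3-(benzyloxy)-2-[4-(benzyloxy)-3-methoxyphenyl]-5-{2-[3-(benzyloxy)phenyl]ethyl}-7-methoxy-3,4-dihydro-2H-chromene
Product: 18 shanciol B, (2R,3S)-2-(4-hydroxy-3-methoxyphenyl)-5-[2-(3-hydroxyphenyl)ethyl]-7-methoxy-3,4-dihydro-2H-chromen-3-ol
Conditions: H2 (1 atm), Pd(OH)2/C, EtOAc/MeOH, rt
Reagents that add atoms: none
Why: Catalytic hydrogenolysis cleaves the two aryl benzyl ethers and the secondary alkyl benzyl ether, while the cyclic C2–O1 benzylic aryl ether is cleaved far more slowly (as in the debenzylation of perbenzylated catechins); neither stereocentre is touched.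

## Compound list

1 | 3-bromo-5-methoxybenzaldehyde | COc1cc(Br)cc(C=O)c1 | starting material
2 | 3-bromo-2-iodo-5-methoxybenzaldehyde | COc1cc(Br)c(I)c(C=O)c1 | intermediate
3 | 1-(benzyloxy)-3-(bromomethyl)benzene | BrCc1cccc(OCc2ccccc2)c1 | starting material
4 | [3-(benzyloxy)benzyl]triphenylphosphonium bromide | [Br-].c1ccc(cc1)[P+](Cc1cccc(OCc2ccccc2)c1)(c1ccccc1)c1ccccc1 | intermediate
5 | [3-(benzyloxy)benzylidene]triphenylphosphorane (ylide, formed in the flask) | c1ccc(cc1)P(=Cc1cccc(OCc2ccccc2)c1)(c1ccccc1)c1ccccc1 | intermediate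
6 | 3-{2-[3-(benzyloxy)phenyl]ethenyl}-1-bromo-2-iodo-5-methoxybenzene (E/Z mixture) | COc1cc(Br)c(I)c(C=Cc2cccc(OCc3ccccc3)c2)c1 | intermediate
7 | 3-{2-[3-(benzyloxy)phenyl]ethyl}-1-bromo-2-iodo-5-methoxybenzene | COc1cc(Br)c(I)c(CCc2cccc(OCc3ccccc3)c2)c1 | intermediate
8 | methyl (2S)-oxirane-2-carboxylate | COC(=O)[C@@H]1CO1 | starting material
9 | (2-{2-[3-(benzyloxy)phenyl]ethyl}-6-bromo-4-methoxyphenyl)magnesium chloride (formed in the flask) | COc1cc(Br)c([Mg]Cl)c(CCc2cccc(OCc3ccccc3)c2)c1 | intermediate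
10 | methyl (2S)-3-(2-{2-[3-(benzyloxy)phenyl]ethyl}-6-bromo-4-methoxyphenyl)-2-hydroxypropanoate | COc1cc(Br)c(C[C@H](O)C(=O)OC)c(CCc2cccc(OCc3ccccc3)c2)c1 | intermediate
11 | methyl (2S)-2-(benzyloxy)-3-(2-{2-[3-(benzyloxy)phenyl]ethyl}-6-bromo-4-methoxyphenyl)propanoate | COc1cc(Br)c(C[C@H](OCc2ccccc2)C(=O)OC)c(CCc2cccc(OCc3ccccc3)c2)c1 | intermediate
12 | (2S)-2-(benzyloxy)-3-(2-{2-[3-(benzyloxy)phenyl]ethyl}-6-bromo-4-methoxyphenyl)-N-methoxy-N-methylpropanamide | COc1cc(Br)c(C[C@H](OCc2ccccc2)C(=O)N(C)OC)c(CCc2cccc(OCc3ccccc3)c2)c1 | intermediate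
13 | 1-(benzyloxy)-4-bromo-2-methoxybenzene | COc1cc(Br)ccc1OCc1ccccc1 | starting material
14 | [4-(benzyloxy)-3-methoxyphenyl]magnesium bromide (formed in the flask) | COc1cc([Mg]Br)ccc1OCc1ccccc1 | intermediate
15 | (2S)-2-(benzyloxy)-1-[4-(benzyloxy)-3-methoxyphenyl]-3-(2-{2-[3-(benzyloxy)phenyl]ethyl}-6-bromo-4-methoxyphenyl)propan-1-one | COc1cc(Br)c(C[C@H](OCc2ccccc2)C(=O)c2ccc(OCc3ccccc3)c(OC)c2)c(CCc2cccc(OCc3ccccc3)c2)c1 | intermediate
16 | (1R,2S)-2-(benzyloxy)-1-[4-(benzyloxy)-3-methoxyphenyl]-3-(2-{2-[3-(benzyloxy)phenyl]ethyl}-6-bromo-4-methoxyphenyl)propan-1-ol (anti) | COc1cc(Br)c(C[C@H](OCc2ccccc2)[C@H](O)c2ccc(OCc3ccccc3)c(OC)c2)c(CCc2cccc(OCc3ccccc3)c2)c1 | intermediate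
17 | (2R,3S)-3-(benzyloxy)-2-[4-(benzyloxy)-3-methoxyphenyl]-5-{2-[3-(benzyloxy)phenyl]ethyl}-7-methoxy-3,4-dihydro-2H-chromene (2,3-trans) | COc1cc(CCc2cccc(OCc3ccccc3)c2)c2c(c1)O[C@H](c1ccc(OCc3ccccc3)c(OC)c1)[C@@H](OCc1ccccc1)C2 | intermediate
18 | shanciol B, (2R,3S)-2-(4-hydroxy-3-methoxyphenyl)-5-[2-(3-hydroxyphenyl)ethyl]-7-methoxy-3,4-dihydro-2H-chromen-3-ol | COc1cc(CCc2cccc(O)c2)c2c(c1)O[C@H](c1ccc(O)c(OC)c1)[C@@H](O)C2 | target

## Step count and risks

Total step count: 11. Longest linear sequence: 10 steps (steps 1, 3, 4, 5, 6, 7, 8, 9, 10, 11 from compound 1).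

The three steps most likely to fail:

**Step 10 (ring closure).** β-Hydride elimination from the arylpalladium alkoxide may outrun C–O reductive elimination. That would oxidise the benzylic carbinol and remove the bromine, or scramble C2 if the elimination is reversible.
Fallback: it sets out from 15 and comes back at 17, and makes the ring C ether from the other side (C2–O1 by displacement).
- LiBH(s-Bu)3 in THF at −78 °C should reduce 15 under Felkin–Anh control to the syn alcohol, (1S,2S)-2-(benzyloxy)-1-[4-(benzyloxy)-3-methoxyphenyl]-3-(2-{2-[3-(benzyloxy)phenyl]ethyl}-6-bromo-4-methoxyphenyl)propan-1-ol F1.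
- Miyaura borylation (B2pin2, PdCl2(dppf), KOAc, dioxane, 80 °C) turns the C8a bromide into the pinacol boronate, (1S,2S)-2-(benzyloxy)-1-[4-(benzyloxy)-3-methoxyphenyl]-3-[2-{2-[3-(benzyloxy)phenyl]ethyl}-4-methoxy-6-(4,4,5,5-tetramethyl-1,3,2-dioxaborolan-2-yl)phenyl]propan-1-ol F2.
- NaBO3·4H2O in THF/H2O oxidises it to the phenol, 2-{(2S,3S)-2-(benzyloxy)-3-[4-(benzyloxy)-3-methoxyphenyl]-3-hydroxypropyl}-3-{2-[3-(benzyloxy)phenyl]ethyl}-5-methoxyphenol F3.
- Mitsunobu ring closure (PPh3, DIAD, THF, 0 °C) displaces the activated C2 hydroxyl by the phenol oxygen with inversion, so the syn alcohol should give the 2,3-trans chroman 17.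

**Step 5 (exchange and epoxide opening).** The hindered, ortho-bromo arylmagnesium may add to the ester carbonyl of the glycidate, open the epoxide too slowly, or lose magnesium halide to an aryne on warming.
Fallback: it sets out from 7 and comes back at 12, and builds C3 by auxiliary-controlled alkylation instead.
- The same exchange (iPrMgCl·LiCl, −40 °C) followed by DMF gives 2-{2-[3-(benzyloxy)phenyl]ethyl}-6-bromo-4-methoxybenzaldehyde F4.
- NaBH4 in MeOH gives (2-{2-[3-(benzyloxy)phenyl]ethyl}-6-bromo-4-methoxyphenyl)methanol F5.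
- PBr3 in CH2Cl2 gives 1-{2-[3-(benzyloxy)phenyl]ethyl}-3-bromo-2-(bromomethyl)-5-methoxybenzene F6.
- Separately, (4R)-4-benzyl-1,3-oxazolidin-2-one is acylated (n-BuLi, benzyloxyacetyl chloride, THF, −78 °C) to (4R)-4-benzyl-3-[(benzyloxy)acetyl]-1,3-oxazolidin-2-one F7.
- The sodium enolate of F7 (NaN(SiMe3)2, THF, −78 °C) is alkylated by F6 on the face away from the auxiliary benzyl group. This should give (4R)-4-benzyl-3-[(2S)-2-(benzyloxy)-3-(2-{2-[3-(benzyloxy)phenyl]ethyl}-6-bromo-4-methoxyphenyl)propanoyl]-1,3-oxazolidin-2-one F8.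
- Transamination with AlMe3 and MeNHOMe·HCl in CH2Cl2 gives 12.

**Step 1 (iodination).** Iodine may enter ortho to the methoxy group instead of para, and the regioisomers may be hard to separate.
Fallback: it sets out from 4 and comes back at 7; an amino group fixes the position of the iodine.
- Wittig methylenation of 4 (aqueous formaldehyde, K2CO3) gives 1-(benzyloxy)-3-ethenylbenzene F9.
- Hydroboration with 9-BBN in THF gives 9-{2-[3-(benzyloxy)phenyl]ethyl}-9-borabicyclo[3.3.1]nonane F10.
- Commercial 2-bromo-4-methoxyaniline is iodinated with NIS at the only open position ortho to the amino group, to 2-bromo-6-iodo-4-methoxyaniline F11.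
- B-alkyl Suzuki–Miyaura coupling of F10 at the C–I bond of F11 (PdCl2(dppf), K3PO4, THF/DMF/H2O, rt) gives 2-{2-[3-(benzyloxy)phenyl]ethyl}-6-bromo-4-methoxyaniline F12.
- Diazotisation (t-BuONO, TsOH·H2O, MeCN, 0 °C) and KI replace the amino group by iodine and give 7.

## Further compounds

F1 | step 10 | (1S,2S)-2-(benzyloxy)-1-[4-(benzyloxy)-3-methoxyphenyl]-3-(2-{2-[3-(benzyloxy)phenyl]ethyl}-6-bromo-4-methoxyphenyl)propan-1-ol | COc1cc(Br)c(C[C@H](OCc2ccccc2)[C@@H](O)c2ccc(OCc3ccccc3)c(OC)c2)c(CCc2cccc(OCc3ccccc3)c2)c1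
F2 | step 10 | (1S,2S)-2-(benzyloxy)-1-[4-(benzyloxy)-3-methoxyphenyl]-3-[2-{2-[3-(benzyloxy)phenyl]ethyl}-4-methoxy-6-(4,4,5,5-tetramethyl-1,3,2-dioxaborolan-2-yl)phenyl]propan-1-ol | COc1cc(B2OC(C)(C)C(C)(C)O2)c(C[C@H](OCc2ccccc2)[C@@H](O)c2ccc(OCc3ccccc3)c(OC)c2)c(CCc2cccc(OCc3ccccc3)c2)c1
F3 | step 10 | 2-{(2S,3S)-2-(benzyloxy)-3-[4-(benzyloxy)-3-methoxyphenyl]-3-hydroxypropyl}-3-{2-[3-(benzyloxy)phenyl]ethyl}-5-methoxyphenol | COc1cc(O)c(C[C@H](OCc2ccccc2)[C@@H](O)c2ccc(OCc3ccccc3)c(OC)c2)c(CCc2cccc(OCc3ccccc3)c2)c1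
F4 | step 5 | 2-{2-[3-(benzyloxy)phenyl]ethyl}-6-bromo-4-methoxybenzaldehyde | COc1cc(Br)c(C=O)c(CCc2cccc(OCc3ccccc3)c2)c1
F5 | step 5 | (2-{2-[3-(benzyloxy)phenyl]ethyl}-6-bromo-4-methoxyphenyl)methanol | COc1cc(Br)c(CO)c(CCc2cccc(OCc3ccccc3)c2)c1
F6 | step 5 | 1-{2-[3-(benzyloxy)phenyl]ethyl}-3-bromo-2-(bromomethyl)-5-methoxybenzene | COc1cc(Br)c(CBr)c(CCc2cccc(OCc3ccccc3)c2)c1
F7 | step 5 | (4R)-4-benzyl-3-[(benzyloxy)acetyl]-1,3-oxazolidin-2-one | O=C(COCc1ccccc1)N1[C@H](Cc2ccccc2)COC1=O
F8 | step 5 | (4R)-4-benzyl-3-[(2S)-2-(benzyloxy)-3-(2-{2-[3-(benzyloxy)phenyl]ethyl}-6-bromo-4-methoxyphenyl)propanoyl]-1,3-oxazolidin-2-one | COc1cc(Br)c(C[C@H](OCc2ccccc2)C(=O)N2[C@H](Cc3ccccc3)COC2=O)c(CCc2cccc(OCc3ccccc3)c2)c1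
F9 | step 1 | 1-(benzyloxy)-3-ethenylbenzene | C=Cc1cccc(OCc2ccccc2)c1
F10 | step 1 | 9-{2-[3-(benzyloxy)phenyl]ethyl}-9-borabicyclo[3.3.1]nonane | C(Cc1cccc(OCc2ccccc2)c1)B1C2CCCC1CCC2
F11 | step 1 | 2-bromo-6-iodo-4-methoxyaniline | COc1cc(Br)c(N)c(I)c1
F12 | step 1 | 2-{2-[3-(benzyloxy)phenyl]ethyl}-6-bromo-4-methoxyaniline | COc1cc(Br)c(N)c(CCc2cccc(OCc3ccccc3)c2)c1
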